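**Retrosynthetic overview**
1. The last step only removes three phenolic benzyl ethers. One earlier operation delivers the C5–C6 bond, the C5 stereocentre, the acetate on O3 and the free O5–H.
2. Enabling feature: the anti C3(OAc)–C4H2–C5(OH) unit. The acetyl C, O3, C3, C4, C5 and the hydrogen on C5 form a six-membered array. The hydroxy acetate is therefore the 1,5-hydride-shift (Tishchenko) isomer of a C5 ketone whose O3 bears an acetaldehyde hemiacetal.
3. Key disconnection C5–C6: this keto hemiacetal is the ring-opened adduct of a 2-(ring B)ethyl carbanion (C6) to the carbonyl carbon (C5) of a temporary 2-methyl-1,3-dioxan-4-one ring. In that ring the acetal C is the future acetyl C and ring O1 is O3.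
4. The dioxanone comes from the (R)-β-hydroxy acid and acetaldehyde. C3 is set by Noyori hydrogenation of the β-keto ester, which is made by γ-benzylation of methyl acetoacetate (C1–C2 bond).
5. Rings: both arenes are bought. The only ring formed is the temporary dioxanone, closed in step 4 and opened in step 6.

Key step: step 6

Remark: the chain is numbered C1 (benzylic CH2 on catechol ring A) to C7 (benzylic CH2 on 4-hydroxyphenyl ring B), and O3 and O5 are the oxygens on C3 and C5. The benzyl chloride of step 1 and the alcohol of step 5 are taken as commercial. Metal salts that differ from an isolated product only by the proton supplied at work-up are not numbered.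

**Step 1**
Reactants: 1 methyl acetoacetate; 2 3,4-bis(benzyloxy)benzyl chloride
Product: 4 methyl 5-[3,4-bis(benzyloxy)phenyl]-3-oxopentanoate, via dilithium dianion 3 (not isolated)
Conditions: LiN(iPr)2 (2.1 equiv), THF, 0 °C; then 2, 0 °C → rt; 1 M HCl
Reagents that add atoms: none
Why: Huckin–Weiler γ-alkylation, in which the dianion attacks the benzylic chloride by SN2 at its more nucleophilic terminal carbon; no stereocentre is formed.

**Step 2**
Reactants: 4 methyl 5-[3,4-bis(benzyloxy)phenyl]-3-oxopentanoate
Product: 5 methyl (3R)-5-[3,4-bis(benzyloxy)phenyl]-3-hydroxypentanoate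
Conditions: RuCl2[(R)-BINAP] (0.5 mol %), H2 (10 bar), MeOH/CH2Cl2, 50 °C
Reagents that add atoms: none
Why: Noyori asymmetric hydrogenation, in which the chelated β-keto ester takes hydride on one face from the (R)-BINAP ruthenium hydride, in the same sense as methyl acetoacetate gives methyl (R)-3-hydroxybutanoate, which sets C3 as R; aryl benzyl ethers are not cleaved by this homogeneous catalyst.

**Step 3**
Reactants: 5 methyl (3R)-5-[3,4-bis(benzyloxy)phenyl]-3-hydroxypentanoate
Product: 6 (3R)-5-[3,4-bis(benzyloxy)phenyl]-3-hydroxypentanoic acid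
Conditions: LiOH, THF/H2O, 0 °C → rt; then 1 M HCl to pH 3
Reagents that add atoms: lithium hydroxide [Li+].[OH-]
Why: Ester saponification by acyl–oxygen cleavage, mild enough to avoid β-elimination and without effect on C3.

**Step 4**
Reactants: 6 (3R)-5-[3,4-bis(benzyloxy)phenyl]-3-hydroxypentanoic acid; 7 acetaldehyde
Product: 9 (2R,6R)-6-{2-[3,4-bis(benzyloxy)phenyl]ethyl}-2-methyl-1,3-dioxan-4-one, via bis(trimethylsilyl) derivative 8 (not isolated)
Conditions: (Me3Si)2NH, CH2Cl2, rt, evaporate; then MeCHO (2 equiv), Me3SiOTf (10 mol %), CH2Cl2, −78 °C; pyridine quench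
Reagents that add atoms: hexamethyldisilazane C[Si](C)(C)N[Si](C)(C)C (its Me3Si groups stand only in 8 and leave again)
Why: Me3SiOTf-catalysed (Noyori-type) acetalization of a bis-silylated β-hydroxy acid, driven by loss of (Me3Si)2O, in which the new acetal centre C2 is set cis to C6 because both substituents sit equatorially; its configuration has no lasting consequence, since this carbon ends as the sp2 acetyl carbon.

**Step 5**
Reactants: 10 2-[4-(benzyloxy)phenyl]ethanol
Product: 11 1-(benzyloxy)-4-(2-bromoethyl)benzene
Conditions: CBr4, PPh3, CH2Cl2, 0 °C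
Reagents that add atoms: carbon tetrabromide BrC(Br)(Br)Br
Why: Appel reaction, an SN2 displacement of the alkoxyphosphonium ion by bromide at a primary carbon under neutral conditions.

**Step 6**
Reactants: 9 (2R,6R)-6-{2-[3,4-bis(benzyloxy)phenyl]ethyl}-2-methyl-1,3-dioxan-4-one; 11 1-(benzyloxy)-4-(2-bromoethyl)benzene
Product: 17 (3R,5R)-1-[3,4-bis(benzyloxy)phenyl]-7-[4-(benzyloxy)phenyl]-5-hydroxyheptan-3-yl acetate, via Grignard reagent 12 (not isolated), via alkylsamarium diiodide 13 (not isolated), via cyclic hemiketal alkoxide 14 (not isolated), via keto hemiacetal alkoxide 15 (not isolated), via samarium aldolate 16 (not isolated)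
Conditions: 11, Mg, THF, rt; SmI3 (1.05 equiv), THF, −40 °C, 1 h; 9 (1.1 equiv), −78 °C, 1 h, then → −10 °C, closed flask; pH 7 phosphate buffer at −10 °C
Reagents that add atoms: none
Why: Proposed new method: the weakly basic primary alkylsamarium 13 should add once to the acylal carbonyl of 9 (this makes the C5–C6 bond), the hemiketal alkoxide 14 should hold at −78 °C until all carbanion is spent (as do the aluminium hemiacetals that iBu2AlH forms from the same ring), and on warming 14 should open to ketone 15, whose O3 carries an I2Sm–O–CH(CH3) hemiacetal that passes its acetal hydrogen to C5 in a 1,5-hydride shift. The closest known reaction types are the single addition of organolithium and organocerium reagents to six-membered lactones, the Evans–Tishchenko reduction of β-hydroxy ketones by acetaldehyde and SmI2, of which 15 is the accepted intermediate, and the aldol–Tishchenko cascade; new is only that a carbanion addition to an acylal feeds this manifold. No ring is closed: the temporary dioxanone ring is opened, its two ring oxygens end as O3 and as the acetyl carbonyl oxygen, its exocyclic oxygen as O5 and its acetal carbon as the acetyl carbon. C5 is controlled by C3 through the chair–chair transition state (ring one: acetal C, O3, C3, C4, C5 and the moving H; ring two: Sm, hemiacetal O, acetal C, H, C5, O5), in which both arylethyl chains and the methyl group lie equatorial, so that hydride reaches the face of C5 that gives the 3,5-anti, here (3R,5R), isomer. The cis acetal of 9 sets free the hemiacetal epimer whose O–Sm bond would point equatorially in this array, so it must first be corrected by reversible loss and return of acetaldehyde 7 by way of aldolate 16, the same pre-equilibrium on which every Evans–Tishchenko reduction rests. The step needs single addition, secured by limiting carbanion and the cold hemiketal, and O3/O5 differentiation, secured because the hydride-donor carbon is bound to O3 alone, so that the acetate can arise nowhere else while O5 stays a trivalent samarium alkoxide until the cold neutral quench.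

**Step 7**
Reactants: 17 (3R,5R)-1-[3,4-bis(benzyloxy)phenyl]-7-[4-(benzyloxy)phenyl]-5-hydroxyheptan-3-yl acetate
Product: 18 (3R,5R)-1-(3,4-dihydroxyphenyl)-5-hydroxy-7-(4-hydroxyphenyl)heptan-3-yl acetate (CNP0249634.2)
Conditions: H2 (1 atm), Pd/C (10 wt %), EtOAc, rt
Reagents that add atoms: none
Why: Catalytic hydrogenolysis of three aryl benzyl ethers in a neutral, non-nucleophilic solvent, which leaves the acetate, the secondary alcohol and both stereocentres untouched, since no other benzylic C–O bond is present.

**Compound list**
1 | methyl acetoacetate | CC(=O)CC(=O)OC | starting material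
2 | 3,4-bis(benzyloxy)benzyl chloride | ClCc1ccc(OCc2ccccc2)c(OCc2ccccc2)c1 | starting material
3 | dilithium dianion of methyl acetoacetate | C=C(O[Li])C=C(OC)O[Li] | intermediate
4 | methyl 5-[3,4-bis(benzyloxy)phenyl]-3-oxopentanoate | COC(=O)CC(=O)CCc1ccc(OCc2ccccc2)c(OCc2ccccc2)c1 | intermediate
5 | methyl (3R)-5-[3,4-bis(benzyloxy)phenyl]-3-hydroxypentanoate | COC(=O)C[C@H](O)CCc1ccc(OCc2ccccc2)c(OCc2ccccc2)c1 | intermediate
6 | (3R)-5-[3,4-bis(benzyloxy)phenyl]-3-hydroxypentanoic acid | OC(=O)C[C@H](O)CCc1ccc(OCc2ccccc2)c(OCc2ccccc2)c1 | intermediate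
7 | acetaldehyde | CC=O | starting material
8 | trimethylsilyl (3R)-5-[3,4-bis(benzyloxy)phenyl]-3-(trimethylsilyloxy)pentanoate | C[Si](C)(C)OC(=O)C[C@H](O[Si](C)(C)C)CCc1ccc(OCc2ccccc2)c(OCc2ccccc2)c1 | intermediate
9 | (2R,6R)-6-{2-[3,4-bis(benzyloxy)phenyl]ethyl}-2-methyl-1,3-dioxan-4-one (cis) | C[C@H]1OC(=O)C[C@@H](CCc2ccc(OCc3ccccc3)c(OCc3ccccc3)c2)O1 | intermediate
10 | 2-[4-(benzyloxy)phenyl]ethanol | OCCc1ccc(OCc2ccccc2)cc1 | starting material
11 | 1-(benzyloxy)-4-(2-bromoethyl)benzene | BrCCc1ccc(OCc2ccccc2)cc1 | intermediate
12 | 2-[4-(benzyloxy)phenyl]ethylmagnesium bromide | Br[Mg]CCc1ccc(OCc2ccccc2)cc1 | intermediate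
13 | {2-[4-(benzyloxy)phenyl]ethyl}samarium diiodide | I[Sm](I)CCc1ccc(OCc2ccccc2)cc1 | intermediate
14 | diiodosamarium alkoxide of the 4-hydroxy-1,3-dioxane adduct (C2 and C6 as in 9, hemiketal carbon undefined) | C[C@H]1OC(CCc2ccc(OCc3ccccc3)cc2)(O[Sm](I)I)C[C@@H](CCc2ccc(OCc3ccccc3)c(OCc3ccccc3)c2)O1 | intermediate
15 | diiodosamarium alkoxide of the O3-(1-hydroxyethyl) keto hemiacetal (C3 R; acetal carbon first as inherited from 9, then equilibrating) | CC(O[Sm](I)I)O[C@H](CCc1ccc(OCc2ccccc2)c(OCc2ccccc2)c1)CC(=O)CCc1ccc(OCc2ccccc2)cc1 | intermediate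
16 | diiodosamarium aldolate of the (R)-β-hydroxy ketone | I[Sm](I)O[C@H](CCc1ccc(OCc2ccccc2)c(OCc2ccccc2)c1)CC(=O)CCc1ccc(OCc2ccccc2)cc1 | intermediate
17 | (3R,5R)-1-[3,4-bis(benzyloxy)phenyl]-7-[4-(benzyloxy)phenyl]-5-hydroxyheptan-3-yl acetate | CC(=O)O[C@H](CCc1ccc(OCc2ccccc2)c(OCc2ccccc2)c1)C[C@H](O)CCc1ccc(OCc2ccccc2)cc1 | intermediate
18 | (3R,5R)-1-(3,4-dihydroxyphenyl)-5-hydroxy-7-(4-hydroxyphenyl)heptan-3-yl acetate | CC(=O)O[C@H](CCc1ccc(O)c(O)c1)C[C@H](O)CCc1ccc(O)cc1 | target

**Total step count:** 7. **Longest linear sequence:** 6 (steps 1, 2, 3, 4, 6, 7).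

**Steps most likely to fail**

1. Step 6.
 - What may go wrong:
  - The hemiketal alkoxide collapses while carbanion is still present, which leads to a second addition at C5.
  - The single equivalent of acetaldehyde escapes or self-condenses, so the hydride shift stalls at the aldolate stage.
  - Retro-aldol cleavage erodes C3.
  - The acetyl group migrates from O3 to O5 in the product alkoxide before the quench.
 - Fallback, by known chemistry only, from 5 back to 17: hydroxy ester 5 is treated with MeNH(OMe)·HCl and iPrMgCl (THF, −20 °C). This should give the Weinreb amide (3R)-5-[3,4-bis(benzyloxy)phenyl]-3-hydroxy-N-methoxy-N-methylpentanamide F1. Excess Grignard reagent 12 (THF, 0 °C) forms the same C5–C6 bond through the stable chelated adduct. Work-up should then give the β-hydroxy ketone (5R)-7-[3,4-bis(benzyloxy)phenyl]-1-[4-(benzyloxy)phenyl]-5-hydroxyheptan-3-one F2. A standard Evans–Tishchenko reduction (excess acetaldehyde 7, SmI2 0.3 equiv, THF, −10 °C) leads to 17. Ketone recovered from an incomplete step 6 enters at this last operation.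

2. Step 4.
 - What may go wrong: acetaldehyde oligomerizes under Me3SiOTf faster than the ring closes, or the acylal opens hydrolytically during isolation.
 - Fallback from 6 back to 9, without free acetaldehyde: acid 6 undergoes Pd(OAc)2-catalysed transvinylation in vinyl acetate to the vinyl ester, vinyl (3R)-5-[3,4-bis(benzyloxy)phenyl]-3-hydroxypentanoate F3. Catalytic camphorsulfonic acid (CH2Cl2, 0 °C) then closes the ring by intramolecular Markovnikov addition of O3–H to the protonated vinyl ester, which gives 9.

3. Step 7.
 - What may go wrong: traces of iodide or samarium carried over from step 6 poison the catalyst and lengthen the exposure, during which the acetyl group may migrate and the catechol may oxidize in air.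
 - Fallback from 17 directly to 18, without a metal catalyst: Lewis-acid debenzylation with BCl3 and pentamethylbenzene as cation scavenger (CH2Cl2, −78 °C). This cleaves aryl benzyl ethers in the presence of esters. A cold methanol quench and isolation under argon follow.

**Further compounds**
F1 | step 6 | (3R)-5-[3,4-bis(benzyloxy)phenyl]-3-hydroxy-N-methoxy-N-methylpentanamide | CON(C)C(=O)C[C@H](O)CCc1ccc(OCc2ccccc2)c(OCc2ccccc2)c1
F2 | step 6 | (5R)-7-[3,4-bis(benzyloxy)phenyl]-1-[4-(benzyloxy)phenyl]-5-hydroxyheptan-3-one | O[C@H](CCc1ccc(OCc2ccccc2)c(OCc2ccccc2)c1)CC(=O)CCc1ccc(OCc2ccccc2)cc1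
F3 | step 4 | vinyl (3R)-5-[3,4-bis(benzyloxy)phenyl]-3-hydroxypentanoate | C=COC(=O)C[C@H](O)CCc1ccc(OCc2ccccc2)c(OCc2ccccc2)c1
F0 | step 7 | none | none
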